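(The data were computed on assumed constants.)

The vessel is closed, stirred and held at constant volume, and the flasks below differ in charge, temperature or time.

| flask | Wa | Ja | Qi | temperature | remark | time |
|---|---|---|---|---|---|---|
| west | 0.011 M | 0.95 equiv | 13 mol% | 45 °C | run made earlier |  |
| north-east | 0.038 M | 0.95 equiv | 13 mol% | 60 °C | run made earlier |  |
| beta | 0.050 M | 0.950 equiv | 13 mol% | 60 °C |  | 6.0 h |
| gamma | 0.012 M | 0.950 equiv | 13 mol% | 60 °C |  | 25 h |

| run | time / h | Ji / % | Wa / % |
|---|---|---|---|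
| west | 1.00 | 0.8 | 100.9 |
| west | 3.00 | 1.7 | 98.7 |
| west | 6.00 | 0 | 100.4 |
| west | 8.00 | 0.2 | 99.3 |
| west | 12.0 | 0.4 | 97.8 |
| north-east | 1.33 | 0 | 96.5 |
| north-east | 2.50 | 2.7 | 94.3 |
| north-east | 4.00 | 7.2 | 86.0 |
| north-east | 5.00 | 12.6 | 80.7 |
| north-east | 6.00 | 17.9 | 75.9 |

(scatter of a reading: 1 percentage point)

- the numbers in the tables scatter by 1 percentage point (one standard deviation)
- where the amount of Wa changes, what is given in equivalents or mol% on it follows

1. which of the two ends with the higher amount of Ji, in percent of the Wa charged ("neither" if they lie within 2 percentage points) (beta / gamma / neither)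
2. Ji at the end, in percent of the Wa charged, beta
3. Ji at the end, in percent of the Wa charged, gamma

The nearest simulated relative of beta is north-east: it has the same temperature, the same equivalents of Ja and the same loading of Qi, and its last reading falls at the time asked. The two differ in the charge of Wa, 0.050 M against 0.038 M, and because Ja and Qi are given on Wa, they scale with it.

I worked with L, the fraction of Wa left, and not with the Ji made. I assumed that the pseudo-first-order rate of Wa, the slope of −ln L against time, is proportional to the charge c. North-east shows a single concentration at this temperature, so this stays an assumption.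

Between 4.00 h and 6.00 h, that slope in north-east reads 0.0625 h⁻¹. Dividing by the charge gives 4.57 × 10⁻⁴ M⁻¹ s⁻¹, which I call κ, the slope of −ln L per unit of Wa charged. It rests on two readings, each scattered by 1 percentage point.

Drawn back, the line reaches L = one at τ = 1.59 h, a start-up delay that I took as equal in beta and gamma. Ji in north-east trailed the Wa lost by 6.2 points at its last reading, and I assumed, with no run to test it, that the same gap held in beta and gamma, so I subtracted it in both flasks.

L = exp(−κ c (t − τ)), Ji = one − L − gap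

beta: L = 69.6 %, Ji = 24.2 %

gamma: L = 63.0 %, Ji = 30.8 %

So beta ends above the 17.9 % of north-east, because its slope is steeper over the same hours. Gamma has the shallower slope, but its product c(t − τ) is larger than that of beta, so I put gamma ahead by 6.6 points.

The forecast gave 25 % for beta and 30 % for gamma, with gamma ahead, “Assuming percent rate scales with concentration”.

The flasks gave 21.7 % for beta and 31.9 % for gamma, so gamma ended higher.

    Wa → Ju (k = 6.80 × 10⁻⁸ s⁻¹, Ea = 115 kJ mol⁻¹)
    Ez → Jo + Vo (k = 0.00150 s⁻¹, Ea = 88.0 kJ mol⁻¹)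
    Qi → Ze (k = 8.80 × 10⁻⁵ s⁻¹, Ea = 100 kJ mol⁻¹)
    Ja + Ze ⇌ Qe (K = 19.0 M⁻¹, k = 0.0430 M⁻¹ s⁻¹, Ea = 68.0 kJ mol⁻¹, ΔH = −12.0 kJ mol⁻¹)
    Wa + Qe → Dz (k = 0.0320 M⁻¹ s⁻¹, Ea = 76.0 kJ mol⁻¹)
    Vo ⇌ Ze + Ji (K = 0.0250 M, k = 4.80 × 10⁻⁴ s⁻¹, Ea = 94.0 kJ mol⁻¹, ΔH = −11.0 kJ mol⁻¹)
    Dz → Ez (k = 0.00160 s⁻¹, Ea = 104 kJ mol⁻¹)
    (constants at 60 °C)

Beta at 6.00 h held 71.7 % of its Wa against the reckoned 69.6 %, and gamma at 25.0 h held 65.2 % against 63.0 %. The neighbouring flask is gamma itself, read earlier, at 6.0 h. With the same κ and τ, its L came to 91.7 %, and subtracting the same gap left Ji at 2.14 %. That flask held 92.6 % of its Wa and 5.51 % of Ji, so its Ji trailed the Wa lost by 1.9 points, less than the 6.2 points I had assumed.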